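**Plan**

- The only stereocentre is C2 of the dihydropyranone ring. It carries the phenyl group, is bonded to ring O1 and lies β to the C4 ketone, so the C2–C1′(phenyl) bond can be cut back to a flat chromone (C2=C3) and a phenyl nucleophile.
- Retrosynthetic cuts, in order: the O5–CH2OMe acetal, the C2–phenyl bond, the O1–C2/C2–C3 unit of the pyranone (C2 from a formamide acetal), the O–MOM bond, and the aryl–geranyl C–C bond.
- Forward: the geranyl chain is joined first to a symmetric acetophenone, the unhindered phenol is capped, the pyranone (the only ring made) is closed through the phenol next to the geranyl group, phenyl is added, and the MOM group is removed.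
- Stereochemistry: 2S comes from the chiral rhodium catalyst in the conjugate arylation; the 2E alkene comes unchanged from geranyl bromide.

Key step: step 4

Assumption: the (S)-biaryl bisphosphine–rhodium catalyst is taken to deliver aryl to chromone C2 in the same facial sense as (S)-BINAP–Rh does to 2-cyclohexenone, which corresponds to the Re face of C2 and the 2S product; a trial on the parent chromone would confirm this, and the (R)-ligand would be used if the sense were opposite.

Geranyl = (2E)-3,7-dimethylocta-2,6-dien-1-yl throughout.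

**Route**

Step 1
Reactants: 1 2',6'-dihydroxy-4'-methoxyacetophenone; 2 geranyl bromide
Product: 3 3'-geranyl-2',6'-dihydroxy-4'-methoxyacetophenone
Conditions: 1 (1.3 equiv), 2 (1.0 equiv), DBU (1.3 equiv), THF, 0 °C to rt
Reagents that add atoms: none
Why: Phenoxide C-alkylation (SN2 at the primary allylic bromide) of the phloroglucinol-type ring, in which C3' and C5' are equivalent by symmetry and each is ortho to one hydroxyl and para to the other, so only one mono-C-geranyl isomer can form and the E alkene of 2 is carried over.

Step 2
Reactants: 3 3'-geranyl-2',6'-dihydroxy-4'-methoxyacetophenone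
Product: 4 3'-geranyl-2'-hydroxy-4'-methoxy-6'-(methoxymethoxy)acetophenone
Conditions: MOMCl (1.05 equiv), i-Pr2NEt (1.5 equiv), CH2Cl2, 0 °C
Reagents that add atoms: chloromethyl methyl ether, COCCl
Why: Williamson-type acetal ether formation should occur at the more accessible phenol, because O6' has only the acetyl group as ortho neighbour whereas O2' is flanked by the acetyl and the geranyl-bearing carbon and stays behind as the chelated phenol.

Step 3
Reactants: 4 3'-geranyl-2'-hydroxy-4'-methoxy-6'-(methoxymethoxy)acetophenone; 5 N,N-dimethylformamide dimethyl acetal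
Product: 7 8-geranyl-7-methoxy-5-(methoxymethoxy)chromone, via enaminone 6 (not isolated)
Conditions: 5 (3 equiv), toluene, 95 °C; evaporate; then AcOH, 50 °C
Reagents that add atoms: none
Why: Enaminone condensation of the methyl ketone followed by mildly acidic intramolecular oxa-Michael addition of the only free phenol and loss of dimethylamine (addition–elimination) closes the 4-pyranone with the geranyl group at C8, and acetic acid buffered by the released amine should be too weak to cleave the MOM ether or cyclise the geranyl chain.

Step 4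
Reactants: 7 8-geranyl-7-methoxy-5-(methoxymethoxy)chromone; 8 phenylboronic acid
Product: 9 (2S)-8-geranyl-7-methoxy-5-(methoxymethoxy)flavanone
Conditions: 8 (3 equiv), [Rh(OH)(cod)]2 (2.5 mol %), (S)-MeO-F12-BIPHEP [(S)-2,2'-bis[bis(3,4,5-trifluorophenyl)phosphino]-6,6'-dimethoxybiphenyl] (5.5 mol %), degassed toluene/H2O (10:1), 30 °C, no added base
Reagents that add atoms: none
Why: Transmetalation of phenylboronic acid to the Rh(I) hydroxide gives a phenyl–rhodium species, the chromone C2=C3 bond inserts syn into Rh–Ph in the enantio-determining carbometalation, and hydrolysis of the resulting oxa-π-allyl rhodium enolate by water releases the flavanone and regenerates Rh–OH. This is the Hayashi–Miyaura rhodium-catalysed asymmetric 1,4-addition of arylboronic acids, a known reaction of chromones with electron-poor biaryl bisphosphines. No ring is closed; only the C2–C1' bond forms. The C2 stereocentre is controlled by the axially chiral (S)-bisphosphine, which should expose the Re face of C2 (O1 > C3 > H) to the migrating phenyl and so give 2S. The step needs 1,4- over 1,2-addition and no retro-oxa-Michael ring opening, which the neutral base-free two-phase medium secures, and chemoselectivity over the geranyl chain, whose unactivated trisubstituted alkenes do not insert into aryl–rhodium. The MOM ether on O5 keeps the peri oxygen from forming an acetylacetonate-like O,O-chelate with rhodium, while ring O1 and the C4 carbonyl polarise C2 enough to offset the electron-rich A ring.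

Step 5
Reactants: 9 (2S)-8-geranyl-7-methoxy-5-(methoxymethoxy)flavanone
Product: 10 (2S)-8-geranyl-5-hydroxy-7-methoxyflavanone
Conditions: HCl (0.5 M in MeOH), MeOH/THF, 0 °C to rt
Reagents that add atoms: none
Why: Acid-catalysed acetal exchange to methanol cleaves the MOM ether, which is activated by the peri C4 carbonyl, and dilute acid at ambient temperature should leave the trisubstituted alkenes and the C2 centre (which can epimerise only by ring opening to the chalcone) untouched.

**Compound list**

1 | 2',6'-dihydroxy-4'-methoxyacetophenone, 1-(2,6-dihydroxy-4-methoxyphenyl)ethanone | CC(=O)c1c(O)cc(OC)cc1O | starting material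
2 | geranyl bromide, (2E)-1-bromo-3,7-dimethylocta-2,6-diene | CC(C)=CCC/C(C)=C/CBr | starting material
3 | 1-{3-[(2E)-3,7-dimethylocta-2,6-dien-1-yl]-2,6-dihydroxy-4-methoxyphenyl}ethanone | CC(=O)c1c(O)cc(OC)c(C/C=C(\C)CCC=C(C)C)c1O | intermediate
4 | 1-{3-[(2E)-3,7-dimethylocta-2,6-dien-1-yl]-2-hydroxy-4-methoxy-6-(methoxymethoxy)phenyl}ethanone | CC(=O)c1c(OCOC)cc(OC)c(C/C=C(\C)CCC=C(C)C)c1O | intermediate
5 | N,N-dimethylformamide dimethyl acetal | COC(OC)N(C)C | starting material
6 | (2E)-3-(dimethylamino)-1-{3-[(2E)-3,7-dimethylocta-2,6-dien-1-yl]-2-hydroxy-4-methoxy-6-(methoxymethoxy)phenyl}prop-2-en-1-one | CN(C)/C=C/C(=O)c1c(OCOC)cc(OC)c(C/C=C(\C)CCC=C(C)C)c1O | intermediate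
7 | 8-[(2E)-3,7-dimethylocta-2,6-dien-1-yl]-7-methoxy-5-(methoxymethoxy)-4H-chromen-4-one | COc1cc(OCOC)c2c(c1C/C=C(\C)CCC=C(C)C)OC=CC2=O | intermediate
8 | phenylboronic acid | OB(O)c1ccccc1 | starting material
9 | (2S)-8-[(2E)-3,7-dimethylocta-2,6-dien-1-yl]-7-methoxy-5-(methoxymethoxy)-2-phenyl-2,3-dihydro-4H-chromen-4-one | COc1cc(OCOC)c2c(c1C/C=C(\C)CCC=C(C)C)O[C@H](c1ccccc1)CC2=O | intermediate
10 | (2S)-8-[(2E)-3,7-dimethylocta-2,6-dien-1-yl]-5-hydroxy-7-methoxy-2-phenyl-2,3-dihydro-4H-chromen-4-one | COc1cc(O)c2c(c1C/C=C(\C)CCC=C(C)C)O[C@H](c1ccccc1)CC2=O | target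

**Count**

Total steps: 5. Longest linear sequence: 5 steps (from 1).

**Steps most likely to fail, with fallbacks**

Step 4. Insertion into the electron-rich, 5,7,8-trisubstituted chromone may be slow enough that protodeboronation of the boronic acid outruns the addition, or facial discrimination may be incomplete. The fallback sets out from 4 and sets the stereocentre by resolution instead of catalysis. Claisen–Schmidt condensation of 4 with benzaldehyde (KOH, EtOH, rt) should give the chalcone (2E)-1-{3-geranyl-2-hydroxy-4-methoxy-6-(methoxymethoxy)phenyl}-3-phenylprop-2-en-1-one F1. Its single free phenol allows only one oxa-Michael ring closure (NaOAc, EtOH, reflux), to racemic 8-geranyl-7-methoxy-5-(methoxymethoxy)flavanone F2. Preparative HPLC on a polysaccharide carbamate chiral phase would separate the enantiomers, and the 2S enantiomer rejoins the route at 9.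

Step 2. Protection may go to the geranyl-flanked hydroxyl or to both hydroxyls, which would lead on to the 6-geranyl chromone. The fallback sets out from 1 and avoids any discrimination between hydroxyls by adding the geranyl group last.
- Because 1 is symmetric, mono-protection (MOMCl, i-Pr2NEt, CH2Cl2) can give only one ether, 2'-hydroxy-4'-methoxy-6'-(methoxymethoxy)acetophenone F3.
- Treatment with 5 and then acetic acid, through (2E)-3-(dimethylamino)-1-[2-hydroxy-4-methoxy-6-(methoxymethoxy)phenyl]prop-2-en-1-one F4, should give 7-methoxy-5-(methoxymethoxy)chromone F5.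
- Electrophilic iodination (NIS, DMF, rt), which for 5,7-dialkoxy chromones and flavones goes to C8, should give 8-iodo-7-methoxy-5-(methoxymethoxy)chromone F6.
- Stille coupling (Pd2(dba)3, AsPh3, DMF, 70 °C) with tributyl(geranyl)stannane F7, made from 2 and Bu3SnLi in THF at −78 °C, would deliver 7.

Step 1. O-alkylation and double alkylation may outweigh mono-C-alkylation of the phenoxide. The fallback sets out from 1 and replaces the phenoxide alkylation by a cross-coupling. Mono-iodination (NIS, MeCN, 0 °C) should give 2',6'-dihydroxy-3'-iodo-4'-methoxyacetophenone F8, in which the site of the new bond is fixed by the halogen. Stille coupling with the stannane F7 described above (Pd(PPh3)4, DMF, 80 °C) then forms the aryl–geranyl bond with the E alkene intact and returns to 3.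

**Further compounds**

F1 | step 4 | (2E)-1-{3-[(2E)-3,7-dimethylocta-2,6-dien-1-yl]-2-hydroxy-4-methoxy-6-(methoxymethoxy)phenyl}-3-phenylprop-2-en-1-one | O=C(/C=C/c1ccccc1)c1c(OCOC)cc(OC)c(C/C=C(\C)CCC=C(C)C)c1O
F2 | step 4 | racemic 8-[(2E)-3,7-dimethylocta-2,6-dien-1-yl]-7-methoxy-5-(methoxymethoxy)-2-phenyl-2,3-dihydro-4H-chromen-4-one | COc1cc(OCOC)c2c(c1C/C=C(\C)CCC=C(C)C)OC(c1ccccc1)CC2=O
F3 | step 2 | 1-[2-hydroxy-4-methoxy-6-(methoxymethoxy)phenyl]ethanone | CC(=O)c1c(O)cc(OC)cc1OCOC
F4 | step 2 | (2E)-3-(dimethylamino)-1-[2-hydroxy-4-methoxy-6-(methoxymethoxy)phenyl]prop-2-en-1-one | CN(C)/C=C/C(=O)c1c(O)cc(OC)cc1OCOC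
F5 | step 2 | 7-methoxy-5-(methoxymethoxy)-4H-chromen-4-one | COc1cc(OCOC)c2c(c1)OC=CC2=O
F6 | step 2 | 8-iodo-7-methoxy-5-(methoxymethoxy)-4H-chromen-4-one | COc1cc(OCOC)c2c(c1I)OC=CC2=O
F7 | step 2 | tributyl[(2E)-3,7-dimethylocta-2,6-dien-1-yl]stannane | CCCC[Sn](CCCC)(CCCC)C/C=C(\C)CCC=C(C)C
F8 | step 1 | 1-(2,6-dihydroxy-3-iodo-4-methoxyphenyl)ethanone | CC(=O)c1c(O)cc(OC)c(I)c1O
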